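**Retrosynthetic overview**
1. The depside ester bond (oxygen on C4 of ring A to the ring B carbonyl) is cut last. This gives benzyl 2,4-dihydroxy-6-pentylbenzoate and a ring B acid whose side-chain ketone is masked as a dioxolane, because the free keto acid would close to an isocoumarin on activation.
2. Ring A rests on one feature: the carboxyl on C1 and the pentyl on C6 are vicinal, with oxygen on C2 beside C1 and oxygen on C4 meta to it. This is the pattern left by 1,2-difunctionalising 3,5-dimethoxybenzyne, so C6–pentyl and C1–CO2H are made together from 2-iodo-3,5-dimethoxyphenyl triflate, n-C5H11MgBr and CO2.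
3. The iodo triflate comes from 3,5-dimethoxyphenol by carbamate-directed ortho-lithiation/iodination and one-pot carbamate cleavage/triflation.
4. Ring B comes from methyl 2,4-dimethoxy-6-methylbenzoate by lateral lithiation and acylation with N-methoxy-N-methylbutanamide, then ketalisation and saponification.
5. No ring is formed at any stage (both benzene rings are bought) and the target has no stereocentre; the end game is ketal hydrolysis, then hydrogenolysis of the benzyl ester.

Key step: step 4

Remark: pentylmagnesium bromide is taken as the commercial ethereal solution (otherwise it is made from 1-bromopentane and magnesium).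

**Step 1**
Reactants: 1 3,5-dimethoxyphenol
Product: 2 3,5-dimethoxyphenyl N-isopropylcarbamate
Conditions: iPrNCO (1.2 equiv), Et3N (0.1 equiv), CH2Cl2, rt
Reagents that add atoms: isopropyl isocyanate, CC(C)N=C=O
Why: Amine-catalysed addition of the phenol O–H across the isocyanate (carbamoylation) should be clean and installs an ortho-directing group that can later be removed under mild base.

**Step 2**
Reactants: 2 3,5-dimethoxyphenyl N-isopropylcarbamate
Product: 6 2-iodo-3,5-dimethoxyphenyl N-isopropylcarbamate, via N-trimethylsilyl carbamate 3 (not isolated), via ortho-lithio N-trimethylsilyl carbamate 4 (not isolated), via N-trimethylsilyl iodo carbamate 5 (not isolated)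
Conditions: TMSOTf (1.05 equiv), TMEDA (1.1 equiv), Et2O, 0 °C → rt; then TMEDA (2 equiv), n-BuLi (2 equiv), −78 °C; then I2, THF, −78 °C → rt; aq. Na2S2O3, then dilute aq. HCl
Reagents that add atoms: iodine, II
Why: In situ N-silylation masks the N–H, and the carbamate, the strongest director on the ring, then steers directed ortho-metalation to the carbon flanked by carbamate and methoxy; at −78 °C the anionic Fries shift is slow, iodine quenches the aryllithium, and the N-silyl group is lost on aqueous work-up.

**Step 3**
Reactants: 6 2-iodo-3,5-dimethoxyphenyl N-isopropylcarbamate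
Product: 8 2-iodo-3,5-dimethoxyphenyl trifluoromethanesulfonate, via 2-iodo-3,5-dimethoxyphenol 7 (not isolated)
Conditions: DBU (1.5 equiv), Et2NH (1.2 equiv), MeCN, 40 °C; then PhNTf2 (1.5 equiv), 40 °C
Reagents that add atoms: N-phenylbis(trifluoromethanesulfonimide), O=S(=O)(N(c1ccccc1)S(=O)(=O)C(F)(F)F)C(F)(F)F
Why: DBU deprotonates the N–H carbamate, which loses isopropyl isocyanate by an E1cB elimination (captured by Et2NH as a urea), and the liberated phenoxide is O-sulfonylated by PhNTf2 in the same flask; the aryl iodide is inert to these conditions.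

**Step 4**
Reactants: 8 2-iodo-3,5-dimethoxyphenyl trifluoromethanesulfonate; 9 pentylmagnesium bromide; 10 carbon dioxide
Product: 14 2,4-dimethoxy-6-pentylbenzoic acid, via magnesiated aryl triflate 11 (not isolated), via 3,5-dimethoxybenzyne 12 (not isolated), via 2,4-dimethoxy-6-pentylphenylmagnesium bromide 13 (not isolated)
Conditions: 8 added slowly to n-C5H11MgBr (3 equiv), THF/Et2O, −78 °C → rt; then CO2 (gas), −20 °C → rt; 1 M HCl
Reagents that add atoms: none
Why: Iodine–magnesium exchange between the doubly ortho-activated aryl iodide and n-C5H11MgBr should give the magnesiated triflate 11, which loses MgBr(OTf) by β-elimination to 3,5-dimethoxybenzyne 12; a second equivalent of the Grignard reagent adds across the strained triple bond (aryne carbomagnesiation) and the resulting arylmagnesium 13 is carboxylated by CO2. The closest known reaction type is the generation of arynes from ortho-iodoaryl triflates with organomagnesium reagents, followed by nucleophilic addition of a Grignard reagent and electrophilic trapping of the new aryl–magnesium bond. No ring is closed and no stereocentre is formed; the two skeletal bonds C6–pentyl and C1–CO2H of ring A are made in one flask. The step needs regioselective addition to the unsymmetrical aryne, and the methoxy group on the carbon next to the triple bond secures it: its inductive pull distorts the aryne so that the remote carbon is the more electrophilic one, and the carbanion develops beside the oxygen, where it is inductively stabilised and can chelate magnesium. The step also needs the exchange to outrun attack of the Grignard reagent at sulfur and the exchange between 13 and unreacted 8, which slow addition of 8 to an excess of the Grignard reagent at −78 °C should ensure.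

**Step 5**
Reactants: 14 2,4-dimethoxy-6-pentylbenzoic acid
Product: 15 2,4-dihydroxy-6-pentylbenzoic acid (olivetolic acid)
Conditions: BBr3 (5 equiv), CH2Cl2, −78 °C → rt; poured onto ice-water, extracted and concentrated without heating
Reagents that add atoms: none
Why: Lewis-acid ether cleavage: BBr3 coordinates each methoxy oxygen and bromide removes the methyl group by SN2 (the chelated ortho ether first), and keeping the mixture at or below room temperature with a cold quench should spare the carboxyl from protodecarboxylation.

**Step 6**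
Reactants: 15 2,4-dihydroxy-6-pentylbenzoic acid
Product: 16 benzyl 2,4-dihydroxy-6-pentylbenzoate
Conditions: BnBr (1.05 equiv), KHCO3 (1.2 equiv), DMF, rt
Reagents that add atoms: benzyl bromide, BrCc1ccccc1
Why: Bicarbonate deprotonates only the carboxylic acid, so SN2 O-alkylation of the carboxylate gives the benzyl ester and leaves both phenols free.

**Step 7**
Reactants: 17 methyl 2,4-dimethoxy-6-methylbenzoate; 18 N-methoxy-N-methylbutanamide
Product: 21 methyl 2,4-dimethoxy-6-(2-oxopentyl)benzoate, via benzylic lithium species 19 (not isolated), via lithium hemiaminal adduct 20 (not isolated)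
Conditions: 17 added to LiN(iPr)2 (2 equiv), THF, −78 °C; then 18 (1.3 equiv), −78 °C; 1 M HCl, −78 → 0 °C
Reagents that add atoms: none
Why: Lateral lithiation of the ortho-toluate gives an ester-stabilised benzylic anion that acylates on the Weinreb amide; the chelated tetrahedral adduct holds until work-up, so over-addition is avoided, and inverse addition at −78 °C limits self-condensation of the toluate.

**Step 8**
Reactants: 21 methyl 2,4-dimethoxy-6-(2-oxopentyl)benzoate
Product: 22 methyl 2,4-dimethoxy-6-[(2-propyl-1,3-dioxolan-2-yl)methyl]benzoate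
Conditions: (TMSOCH2)2 (1.5 equiv), TMSOTf (0.05 equiv), CH2Cl2, −78 → −20 °C; pyridine quench
Reagents that add atoms: 1,2-bis(trimethylsilyloxy)ethane, C[Si](C)(C)OCCO[Si](C)(C)C
Why: Silyl triflate-catalysed ketalisation with the bis-silyl ether of ethylene glycol is aprotic and driven by formation of hexamethyldisiloxane, so the unhindered ketone is protected at low temperature without acid-promoted lactonisation onto the neighbouring ester.

**Step 9**
Reactants: 22 methyl 2,4-dimethoxy-6-[(2-propyl-1,3-dioxolan-2-yl)methyl]benzoate
Product: 23 2,4-dimethoxy-6-[(2-propyl-1,3-dioxolan-2-yl)methyl]benzoic acid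
Conditions: KOH (10 equiv), DMSO/H2O, 90 °C; then cold 1 M HCl to pH 4–5, 0 °C
Reagents that add atoms: potassium hydroxide, [K+].[OH-]
Why: Saponification of the di-ortho-substituted methyl ester needs poorly solvated hydroxide in hot aqueous DMSO; the dioxolane is stable to base and should survive the brief, cold, weakly acidic work-up.

**Step 10**
Reactants: 23 2,4-dimethoxy-6-[(2-propyl-1,3-dioxolan-2-yl)methyl]benzoic acid; 16 benzyl 2,4-dihydroxy-6-pentylbenzoate
Product: 24 benzyl 4-({2,4-dimethoxy-6-[(2-propyl-1,3-dioxolan-2-yl)methyl]benzoyl}oxy)-2-hydroxy-6-pentylbenzoate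
Conditions: DCC (1.2 equiv), DMAP (0.2 equiv), CH2Cl2, 0 °C → rt
Reagents that add atoms: none
Why: Steglich esterification; the hydroxyl on C4 is free and unhindered, whereas the hydroxyl on C2 is hydrogen-bonded to the ester carbonyl and flanked by it, so acylation should go at O4, and the ketal stops the activated acid from closing onto its own enol.

**Step 11**
Reactants: 24 the ketal-protected depside benzyl ester
Product: 25 benzyl 4-{[2,4-dimethoxy-6-(2-oxopentyl)benzoyl]oxy}-2-hydroxy-6-pentylbenzoate
Conditions: 1 M aq. HCl/THF (1:4), rt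
Reagents that add atoms: water, O
Why: Acid-catalysed hydrolysis of the dioxolane through the oxocarbenium ion is fast at room temperature, where the aryl ester and the benzyl ester are stable.

**Step 12**
Reactants: 25 benzyl 4-{[2,4-dimethoxy-6-(2-oxopentyl)benzoyl]oxy}-2-hydroxy-6-pentylbenzoate
Product: 26 4-{[2,4-dimethoxy-6-(2-oxopentyl)benzoyl]oxy}-2-hydroxy-6-pentylbenzoic acid (target)
Conditions: H2 (1 atm), 10% Pd/C, EtOAc, rt
Reagents that add atoms: none
Why: Hydrogenolysis of the benzyl ester on Pd/C is neutral, so the salicylic acid is released without acid or heat; the aryl ester, the dialkyl ketone and the aryl ethers are not reduced under these conditions.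

**Compound list**
1 | 3,5-dimethoxyphenol | COc1cc(O)cc(OC)c1 | starting material
2 | 3,5-dimethoxyphenyl N-isopropylcarbamate | COc1cc(OC)cc(OC(=O)NC(C)C)c1 | intermediate
3 | 3,5-dimethoxyphenyl N-isopropyl-N-(trimethylsilyl)carbamate | COc1cc(OC)cc(OC(=O)N(C(C)C)[Si](C)(C)C)c1 | intermediate
4 | 2-lithio-3,5-dimethoxyphenyl N-isopropyl-N-(trimethylsilyl)carbamate | COc1cc(OC)c([Li])c(OC(=O)N(C(C)C)[Si](C)(C)C)c1 | intermediate
5 | 2-iodo-3,5-dimethoxyphenyl N-isopropyl-N-(trimethylsilyl)carbamate | COc1cc(OC)c(I)c(OC(=O)N(C(C)C)[Si](C)(C)C)c1 | intermediate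
6 | 2-iodo-3,5-dimethoxyphenyl N-isopropylcarbamate | COc1cc(OC)c(I)c(OC(=O)NC(C)C)c1 | intermediate
7 | 2-iodo-3,5-dimethoxyphenol | COc1cc(OC)c(I)c(O)c1 | intermediate
8 | 2-iodo-3,5-dimethoxyphenyl trifluoromethanesulfonate | COc1cc(OC)c(I)c(OS(=O)(=O)C(F)(F)F)c1 | intermediate
9 | pentylmagnesium bromide | CCCCC[Mg]Br | starting material
10 | carbon dioxide | O=C=O | starting material
11 | 2-(bromomagnesio)-3,5-dimethoxyphenyl trifluoromethanesulfonate | COc1cc(OC)c([Mg]Br)c(OS(=O)(=O)C(F)(F)F)c1 | intermediate
12 | 3,5-dimethoxybenzyne (1,2-didehydro-3,5-dimethoxybenzene) | COC1=CC(OC)=CC#C1 | intermediate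
13 | 2,4-dimethoxy-6-pentylphenylmagnesium bromide | CCCCCc1cc(OC)cc(OC)c1[Mg]Br | intermediate
14 | 2,4-dimethoxy-6-pentylbenzoic acid | CCCCCc1cc(OC)cc(OC)c1C(=O)O | intermediate
15 | 2,4-dihydroxy-6-pentylbenzoic acid | CCCCCc1cc(O)cc(O)c1C(=O)O | intermediate
16 | benzyl 2,4-dihydroxy-6-pentylbenzoate | CCCCCc1cc(O)cc(O)c1C(=O)OCc1ccccc1 | intermediate
17 | methyl 2,4-dimethoxy-6-methylbenzoate | COC(=O)c1c(C)cc(OC)cc1OC | starting material
18 | N-methoxy-N-methylbutanamide | CCCC(=O)N(C)OC | starting material
19 | methyl 2-(lithiomethyl)-4,6-dimethoxybenzoate | COC(=O)c1c(C[Li])cc(OC)cc1OC | intermediate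
20 | lithium alkoxide of the N-methoxy-N-methyl hemiaminal (adduct of 19 and 18) | CCCC(O[Li])(Cc1cc(OC)cc(OC)c1C(=O)OC)N(C)OC | intermediate
21 | methyl 2,4-dimethoxy-6-(2-oxopentyl)benzoate | CCCC(=O)Cc1cc(OC)cc(OC)c1C(=O)OC | intermediate
22 | methyl 2,4-dimethoxy-6-[(2-propyl-1,3-dioxolan-2-yl)methyl]benzoate | CCCC1(Cc2cc(OC)cc(OC)c2C(=O)OC)OCCO1 | intermediate
23 | 2,4-dimethoxy-6-[(2-propyl-1,3-dioxolan-2-yl)methyl]benzoic acid | CCCC1(Cc2cc(OC)cc(OC)c2C(=O)O)OCCO1 | intermediate
24 | benzyl 4-({2,4-dimethoxy-6-[(2-propyl-1,3-dioxolan-2-yl)methyl]benzoyl}oxy)-2-hydroxy-6-pentylbenzoate | CCCCCc1cc(OC(=O)c2c(CC3(CCC)OCCO3)cc(OC)cc2OC)cc(O)c1C(=O)OCc1ccccc1 | intermediate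
25 | benzyl 4-{[2,4-dimethoxy-6-(2-oxopentyl)benzoyl]oxy}-2-hydroxy-6-pentylbenzoate | CCCCCc1cc(OC(=O)c2c(CC(=O)CCC)cc(OC)cc2OC)cc(O)c1C(=O)OCc1ccccc1 | intermediate
26 | 4-{[2,4-dimethoxy-6-(2-oxopentyl)benzoyl]oxy}-2-hydroxy-6-pentylbenzoic acid | CCCCCc1cc(OC(=O)c2c(CC(=O)CCC)cc(OC)cc2OC)cc(O)c1C(=O)O | target

**Totals**
Total step count: 12.
Longest linear sequence: 9 steps (steps 1, 2, 3, 4, 5, 6, 10, 11, 12).

**Steps most likely to fail**

1. Step 4. Exchange between the product arylmagnesium and unreacted iodo triflate, or addition of an arylmagnesium species to the aryne, may divert material to iodoarene and biaryl. Carboxylation of the di-ortho-substituted arylmagnesium may also be incomplete, leaving protonated arene. Fallback, setting out from 1 and 9 and returning at 14: 1 is triflated (Tf2O, pyridine, CH2Cl2, 0 °C) to 3,5-dimethoxyphenyl trifluoromethanesulfonate F1. Kumada coupling of F1 with 9 (PdCl2(dppf) cat., Et2O/THF, reflux) gives 1,3-dimethoxy-5-pentylbenzene F2. Vilsmeier–Haack formylation (POCl3, DMF, 0 → 80 °C) goes para to one methoxy group and ortho to the pentyl group rather than between the two methoxy groups, giving 2,4-dimethoxy-6-pentylbenzaldehyde F3. Pinnick oxidation (NaClO2, NaH2PO4, 2-methyl-2-butene, t-BuOH/H2O, rt) then gives 14.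

2. Step 5. Protodecarboxylation of the electron-rich salicylic acid may compete while the ethers are cleaved, or cleavage of the para methoxy group may stall. Fallback, setting out from 14 and returning at 15: the acid is esterified (MeI, K2CO3, DMF, rt) to methyl 2,4-dimethoxy-6-pentylbenzoate F4, so that no acyloxyborane can form. BBr3 (CH2Cl2, −78 → 0 °C) then gives methyl 2,4-dihydroxy-6-pentylbenzoate F5. Saponification under strongly basic conditions, where the phenoxide–carboxylate resists loss of CO2 (KOH, aq. MeOH, reflux under argon; cold acidification), gives 15.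

3. Step 10. Acyl transfer from the di-ortho-substituted acid may be slow enough for the O-acylisourea to rearrange to the N-acylurea, and some acylation at the chelated hydroxyl may occur. Fallback, setting out from 23 and 16 and returning at 24: 23 is converted with cyanuric fluoride and pyridine (CH2Cl2, −10 °C → rt) into the isolable 2,4-dimethoxy-6-[(2-propyl-1,3-dioxolan-2-yl)methyl]benzoyl fluoride F6. Compound 16 is deprotonated at its more acidic, non-chelated C4 hydroxyl (NaH, 1 equiv, THF, 0 °C), and the phenoxide is acylated by F6 (0 °C → rt) to give 24.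

**Further compounds**
F1 | step 4 | 3,5-dimethoxyphenyl trifluoromethanesulfonate | COc1cc(OC)cc(OS(=O)(=O)C(F)(F)F)c1
F2 | step 4 | 1,3-dimethoxy-5-pentylbenzene | CCCCCc1cc(OC)cc(OC)c1
F3 | step 4 | 2,4-dimethoxy-6-pentylbenzaldehyde | CCCCCc1cc(OC)cc(OC)c1C=O
F4 | step 5 | methyl 2,4-dimethoxy-6-pentylbenzoate | CCCCCc1cc(OC)cc(OC)c1C(=O)OC
F5 | step 5 | methyl 2,4-dihydroxy-6-pentylbenzoate | CCCCCc1cc(O)cc(O)c1C(=O)OC
F6 | step 10 | 2,4-dimethoxy-6-[(2-propyl-1,3-dioxolan-2-yl)methyl]benzoyl fluoride | CCCC1(Cc2cc(OC)cc(OC)c2C(=O)F)OCCO1
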